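**Retrosynthetic overview**
- Target 9 comes from 3-(4-acetoxyphenyl)propyl docosanoate 8 by selective aminolysis of the aryl acetate.
- 8 is cut between the oxygen-bearing CH2 (propyl C1) and the central CH2 (propyl C2). This gives a (docosanoyloxy)methyl radical and 4-acetoxystyrene 5, joined by a photoredox decarboxylative anti-Markovnikov hydroalkylation.
- Enabling feature: propyl C3 sits directly on the para-oxygenated benzene ring, so C2=C3 can be a styrene double bond. Its terminal carbon C2 accepts the radical because the spin lands on benzylic C3. Propyl C1 carries the ester oxygen, which stabilises the attacking radical and lets the carboxyl group of glycolic acid serve as a traceless radical handle.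
- The radical precursor 4 is the N-hydroxyphthalimide ester of 2-(docosanoyloxy)acetic acid 3, made from docosanoyl chloride 1 and glycolic acid 2.
- No ring is formed. The benzene ring is bought with 5, and the phthalimide ring is a temporary activating group lost in the key step.

Key step: step 3

Remark: the target has no stereocentre and no stereogenic double bond, so it is one achiral compound and the route needs no stereocontrol.

**Step 1**
Reactants: 1 docosanoyl chloride; 2 glycolic acid
Product: 3 2-(docosanoyloxy)acetic acid
Conditions: 2 (1.5 equiv), pyridine (2.5 equiv), DMAP (5 mol%), THF, 0 °C to rt; 1 M HCl work-up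
Reagents that add atoms: none
Why: Pyridine/DMAP-promoted O-acylation (Einhorn-type esterification) of the primary hydroxyl of an α-hydroxy acid with an acyl chloride is standard, and any mixed anhydride formed at the carboxylate should pass its docosanoyl group to the neighbouring hydroxyl through a five-membered transition state or be hydrolysed in the work-up; no stereocentre is formed.

**Step 2**
Reactants: 3 2-(docosanoyloxy)acetic acid
Product: 4 1,3-dioxoisoindolin-2-yl 2-(docosanoyloxy)acetate
Conditions: N-hydroxyphthalimide (1.1 equiv), DIC (1.1 equiv), DMAP (10 mol%), CH2Cl2, rt
Reagents that add atoms: N-hydroxyphthalimide, O=C1c2ccccc2C(=O)N1O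
Why: Steglich-type carbodiimide coupling of a carboxylic acid with N-hydroxyphthalimide is the standard entry to redox-active esters and leaves the alkyl docosanoate untouched; no stereocentre is formed.

**Step 3**
Reactants: 4 1,3-dioxoisoindolin-2-yl 2-(docosanoyloxy)acetate; 5 4-acetoxystyrene (4-vinylphenyl acetate, freed from stabiliser on a short alumina plug)
Product: 8 3-(4-acetoxyphenyl)propyl docosanoate, via (docosanoyloxy)methyl radical 6 (not isolated), via benzylic adduct radical 7 (not isolated)
Conditions: Ru(bpy)3(PF6)2 (1 mol%), Hantzsch ester (2 equiv), 5 (2.5 equiv), degassed CH2Cl2, 450 nm LEDs, rt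
Reagents that add atoms: none
Why: Excited Ru(II) is reductively quenched by the Hantzsch ester and Ru(I) transfers an electron to the phthalimide unit of 4, whose radical anion breaks the N–O bond and loses CO2 to give the oxygen-stabilised primary radical 6; 6 adds to the unsubstituted vinyl carbon of 5 to give 7, which takes a hydrogen atom from the Hantzsch ester or its radical cation to give 8, and the dihydropyridyl radical so formed can reduce further 4, so a chain supports the photocatalytic cycle. The closest known reaction type is the photoredox decarboxylative Giese-type hydroalkylation of vinylarenes and electron-poor alkenes with N-(acyloxy)phthalimides and Hantzsch ester, in which α-oxygenated alkyl radicals are established partners. No ring is closed and no stereocentre is created. The regioselectivity needed (attack at the terminal carbon only) is secured by the benzene ring of 5, which stabilises the new radical only if it lies on the benzylic carbon. The chemoselectivity needed is addition of 6 before premature hydrogen abstraction, favoured by the excess of cheap 5, and a single addition instead of telomerisation, favoured because hydrogen transfer from the weak C4–H bond of excess Hantzsch ester to 7 should outrun the slow addition of a benzylic radical to styrene. Termination must stay at the radical level, and it should, because Ru(I) is not reducing enough to turn the secondary benzylic radical 7 into a carbanion; O-to-C acyl shift or cyclopropane closure with loss of docosanoate is therefore not expected, and the neutral medium spares the aryl acetate and the alkyl ester.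

**Step 4**
Reactants: 8 3-(4-acetoxyphenyl)propyl docosanoate
Product: 9 3-(4-hydroxyphenyl)propyl docosanoate
Conditions: pyrrolidine (3 equiv), THF, 0 °C to rt; dilute HCl work-up
Reagents that add atoms: none
Why: Chemoselective aminolysis of an activated ester: the aryl acetate has a phenoxide leaving group and should be cleaved by a secondary amine at room temperature, whereas the alkyl docosanoate with its alkoxide leaving group is inert under these conditions; no stereocentre is involved.

**Compound list**
1 | docosanoyl chloride | CCCCCCCCCCCCCCCCCCCCCC(=O)Cl | starting material
2 | glycolic acid | OCC(=O)O | starting material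
3 | 2-(docosanoyloxy)acetic acid | CCCCCCCCCCCCCCCCCCCCCC(=O)OCC(=O)O | intermediate
4 | 1,3-dioxoisoindolin-2-yl 2-(docosanoyloxy)acetate | CCCCCCCCCCCCCCCCCCCCCC(=O)OCC(=O)ON1C(=O)c2ccccc2C1=O | intermediate
5 | 4-acetoxystyrene (4-vinylphenyl acetate) | C=Cc1ccc(OC(C)=O)cc1 | starting material
6 | (docosanoyloxy)methyl radical (not isolated) | CCCCCCCCCCCCCCCCCCCCCC(=O)O[CH2] | intermediate
7 | 1-(4-acetoxyphenyl)-3-(docosanoyloxy)propyl radical (not isolated) | CCCCCCCCCCCCCCCCCCCCCC(=O)OCC[CH]c1ccc(OC(C)=O)cc1 | intermediate
8 | 3-(4-acetoxyphenyl)propyl docosanoate | CCCCCCCCCCCCCCCCCCCCCC(=O)OCCCc1ccc(OC(C)=O)cc1 | intermediate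
9 | 3-(4-hydroxyphenyl)propyl docosanoate | CCCCCCCCCCCCCCCCCCCCCC(=O)OCCCc1ccc(O)cc1 | target

Total step count: 4. Longest linear sequence: 4 (1 → 3 → 4 → 8 → 9).

**Steps most likely to fail**

**Step 3.** The acyloxymethyl radical may be quenched by hydrogen transfer before it adds. The benzylic radical may also add to more styrene, so that telomers form. The fallback sets out from 4 and comes back at 8. It replaces the alkene with a saturated partner and makes the same C–C bond by a nickel-electrocatalytic doubly decarboxylative C(sp3)–C(sp3) cross-coupling.
- Commercial 3-(4-hydroxyphenyl)propanoic acid is acetylated (Ac2O, pyridine) to 3-(4-acetoxyphenyl)propanoic acid F1.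
- F1 is converted (N-hydroxyphthalimide, DIC, DMAP, CH2Cl2) into 1,3-dioxoisoindolin-2-yl 3-(4-acetoxyphenyl)propanoate F2.
- F2 (3 equiv) and 4 are electrolysed together (NiCl2·6H2O, tridentate nitrogen ligand, NaI, DMF, Mg anode, RVC cathode, constant current).
- This should give 8 after chromatographic removal of the symmetrical dimers.

**Step 1.** Acylation may occur at the carboxylate instead of the hydroxyl, and glycolic acid may self-esterify, which would lower the purity of the acid. The fallback sets out from 1 and comes back at 3, and it masks the carboxyl group.
- 1 is treated with commercial benzyl glycolate (pyridine, DMAP, CH2Cl2) to give benzyl 2-(docosanoyloxy)acetate F3.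
- Hydrogenolysis of F3 (H2, Pd/C, THF/EtOAc) should deliver 3.

**Step 4.** Discrimination between the two esters may be incomplete, with partial aminolysis of the docosanoate or acyl transfer to the liberated phenoxide. The fallback sets out from 4 and comes back at 9. It changes the phenol mask to one removed without any nucleophile.
- 4 is coupled with commercial 1-(benzyloxy)-4-vinylbenzene under the hydroalkylation conditions of step 3 to give 3-[4-(benzyloxy)phenyl]propyl docosanoate F4.
- Hydrogenolysis of F4 (H2, Pd/C, THF/EtOAc) should give 9.

**Further compounds**
F1 | step 3 | 3-(4-acetoxyphenyl)propanoic acid | CC(=O)Oc1ccc(CCC(=O)O)cc1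
F2 | step 3 | 1,3-dioxoisoindolin-2-yl 3-(4-acetoxyphenyl)propanoate | CC(=O)Oc1ccc(CCC(=O)ON2C(=O)c3ccccc3C2=O)cc1
F3 | step 1 | benzyl 2-(docosanoyloxy)acetate | CCCCCCCCCCCCCCCCCCCCCC(=O)OCC(=O)OCc1ccccc1
F4 | step 4 | 3-[4-(benzyloxy)phenyl]propyl docosanoate | CCCCCCCCCCCCCCCCCCCCCC(=O)OCCCc1ccc(OCc2ccccc2)cc1
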